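The pitfall in this flask was to count the free monomer that had vanished as chain, when part of it may have gone with the protic impurity.

| flask | free monomer | protic impurity | initiator | remark | time |
|---|---|---|---|---|---|
| south-west | 0.050 M | 0.010 M | 0.95 mM | run made earlier |  |
| south | 0.050 M | 0.022 M | 0.95 mM | run made earlier |  |
| north-east | 0.025 M | 0.015 M | 0.95 mM | run made earlier |  |
| flask | 0.050 M | 0.0150 M | 0.95 mM |  | 10 d |

- south-west (time / d: monomer in chains / %, free monomer / %): 0.500: 17.3, 75.9; 1.67: 42.3, 44.6; 3.00: 55.1, 28.1; 4.00: 60.3, 21.1; 6.00: 66.4, 15.4; 8.00: 68.9, 9.4
- south (time / d: monomer in chains / %, free monomer / %): 0.500: 16.3, 69.4; 1.67: 37.3, 35.9; 3.00: 47.3, 20.7; 4.00: 50.9, 14.9; 6.00: 55.4, 8.4; 8.00: 56.9, 5.7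
- north-east (time / d: monomer in chains / %, free monomer / %): 0.625: 19.0, 68.2; 1.25: 31.9, 48.1; 2.50: 46.8, 26.5; 4.00: 53.1, 14.8; 8.00: 57.5, 4.7

(each reading ± 0.5 percentage points)

- whether the average number of monomer units in a chain (chains begun, living or dead) reaches 10 by 10 d (no / yes)
- average number of monomer units in a chain (chains begun, living or dead) at 10 d

- the average divides the monomer in chains by the number of chains begun, living and dead together
- the numbers in the tables scatter by 0.5 percentage points (one standard deviation)
- the earlier runs do not show the number of chains; that part of a forecast is a guess

I reckoned with the full length F = 52.6, the free monomer charged per initiator. If each initiator begins one chain, which is a guess, the average length (degree of polymerisation) is F times the fraction in chains.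

The flask has more impurity than the south-west run and less than the south run. From below, the south run's 56.9% in chains at 8.00 d gives 29.9. From above, the south-west run's 68.9% plus its 9.4% still free gives 41.2.

To tighten this, I placed the flask 0.417 of the way between those runs, which gave 63.9% in chains at 8.00 d, or 33.6. Going round once more, I added the same mix of the runs' last gains, 2.1 percentage points, as a ceiling for the next equal interval, which gave 34.7.

The forecast said yes, with a length of 34 between 28 and 45: “Chains begun are probably about the initiator”. Its 34 lies between my 2 tightened figures, which are estimates on the same guess and not bounds.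

The flask gave yes, passing 10 at 0.564 d and standing at 34.4 at 10 d.

    free monomer → uncatalysed product (k = 7.50 × 10⁻⁶ min⁻¹)
    2 living end → dead end (k = 0.140 M⁻¹ min⁻¹)
    free monomer + initiator → living end + monomer in chains (k = 0.140 M⁻¹ min⁻¹)
    protic impurity + free monomer → quenched substrate (k = 0.0120 M⁻¹ min⁻¹)
    free monomer + living end → monomer in chains + living end, rate k5*[living end]*[free monomer] (k = 0.350 M⁻¹ min⁻¹)

At 1.23 d the flask's free monomer was entering chains 2.8 times as fast as it was being quenched. At 10.0 d the flask held 65.3% in chains against 26.1% as quenched substrate, and F times that share in chains gives 34.4. For the north-east run, F is 26.3, so on the same guess its 57.5% in chains at 8.00 d reads as a length of 15.1.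

All runs are simulated on assumed constants.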